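The runs were generated by integration for an exercise; noise was put on by code.

The unit I worked in was the decade, a fall of a concentration by a power of ten, and a long tail counted in it is a short subtraction of exponents.

| flask | substrate | partner A | partner B | remark | time |
|---|---|---|---|---|---|
| midnight | 0.20 M | 0.40 M | 0.30 M | the very flask that is asked about, followed so far |  |
| dusk | 0.40 M | 0.40 M | 0.30 M | run made earlier |  |
| flask | 0.20 M | 0.400 M | 0.300 M |  | 30 d |

| run | time / d | target / % | dormant form / % | open intermediate / % |
|---|---|---|---|---|
| midnight | 0.625 | 0 | 17.7 | 10.0 |
| midnight | 1.25 | 0.3 | 29.4 | 15.4 |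
| midnight | 2.08 | 1.2 | 38.4 | 19.3 |
| midnight | 3.00 | 3.2 | 43.3 | 22.1 |
| midnight | 5.00 | 5.1 | 47.1 | 22.8 |
| midnight | 10.0 | 9.7 | 45.7 | 22.4 |
| dusk | 2.08 | 0.5 | 38.9 | 18.1 |
| dusk | 4.00 | 3.0 | 47.2 | 20.8 |
| dusk | 6.00 | 4.9 | 49.3 | 20.8 |
| dusk | 8.00 | 5.6 | 49.0 | 21.5 |
| dusk | 10.0 | 7.0 | 48.3 | 20.4 |
| dusk | 12.0 | 7.5 | 48.2 | 20.8 |

(standard deviation of a reading: 0.3 percentage points)

- steps under discussion: second intermediate -> side product; partner B + partner A -> second intermediate; substrate + partner B -> open intermediate; open intermediate + second intermediate -> target; substrate <-> dormant form

- concentration of target at 30 d, in M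
- concentration of dormant form at 30 d, in M
- concentration of open intermediate at 30 d, in M
- concentration of second intermediate at 30 d, in M

1. I began with the main step, substrate + partner B. Over the first midnight interval I took mean free substrate as 0.172 M. I counted [partner B] lost as 3 times the open intermediate made, since partner A is charged at twice the substrate, which put mean [partner B] at 0.270 M. That reading gave a constant of 0.688 M⁻¹ d⁻¹, and with [substrate] held at its charge, my decade time for [partner B] came to 16.7 d.

2. Then I added the dormant form. At the last midnight reading it stood at 2.06 times free substrate, and the balance of the readings put [substrate] at 0.0444 M, which stretched my decade to 75.4 d.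

3. Then I added partner A. At that last midnight reading I booked the partner B not found in open intermediate or target through partner A, as if none stood free, which put [partner A] near 0.164 M, more than free substrate. With the same constant assumed for both steps, [partner B] decays as a pseudo-first-order species, and the decade time, ln(10) divided by the constant times [partner A] + [substrate], came to 16.0 d.

4. Last came the rest. Midnight target grew at 0.00184 M d⁻¹ around 7.50 d, and with the same constant again this meant [second intermediate] near 0.0597 M. I assumed it follows the tail of its feed, which left 1.40 decades to go and my [second intermediate] of 0.00237 M.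

5. The forecast gave [target] 0.032 M, [dormant form] 0.085 M, [open intermediate] 0.042 M and [second intermediate] 0.008 M, saying: “So second intermediate is leaking to side product”. My [second intermediate] lay below its figure.

6. The flask gave [target] 0.0260 M, [dormant form] 0.0868 M, [open intermediate] 0.0439 M and [second intermediate] 0.00140 M.

    second intermediate → side product (k = 0.0100 h⁻¹)
    partner B + partner A → second intermediate (k = 0.0300 M⁻¹ h⁻¹)
    substrate + partner B → open intermediate (k = 0.0300 M⁻¹ h⁻¹)
    open intermediate + second intermediate → target (k = 0.0300 M⁻¹ h⁻¹)
    substrate ⇌ dormant form (K = 2.00, k = 0.0150 h⁻¹)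

The flask's [partner B] went from 4.44% of charge at 15.0 d to 0.424% at 30.0 d, a decade in 14.7 d against my 16.0 d. In the neighbour charged with 0.080 M of substrate, the [partner A] and [substrate] left at the end give a decade time of 22.0 d. Assuming for it the level I reckoned back for the flask at 7.50 d, that puts the neighbour's [second intermediate] at 0.00336 M, and the neighbour holds 0.00319 M.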